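Ring B is disconnected at C8–C9. These adjacent carbons can each be placed α to a carbonyl group that is removed later, a C7 ketone and the C11 aryl ketone, so the C8–C9 bond sits in the middle of a 1,4-dicarbonyl array. Oxidation of the dilithium bis-enolate of that diketone with Fe(acac)3 joins the two α-carbons in one operation: it closes ring B onto ring A as a trans-decalin and sets quaternary C9 and C8. The substrate is a ring A cyclohexane with C4 masked as a dioxolane, a 2-oxobutyl arm on quaternary C5 and a trans 1-aroylethyl arm on C10, assembled by asymmetric vinyl conjugate addition–alkylation of 2-methylcyclohex-2-enone.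

Key step: step 10

Remark on numbering: atoms carry the numbers of the avarane skeleton (decalin C1–C10, C4 bearing the exocyclic carbon, C11 benzylic), also in the monocyclic intermediates; every bicyclic compound has 5β-, 8β- and 9β-methyl groups and 10α-H.
Assumption: the (S)-configured carbene ligand of step 1 is taken to deliver the vinyl group to the face of C10 that leads to 5; if the sense proves opposite, the enantiomeric ligand is used.

Step 1
Reactants: 1 2-methylcyclohex-2-en-1-one; 2 ethenylmagnesium bromide; 3 2-(bromomethyl)but-1-ene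
Product: 5 (2S,3S)-3-ethenyl-2-methyl-2-(2-methylidenebutyl)cyclohexan-1-one, via magnesium enolate 4 (not isolated)
Conditions: Cu(OTf)2 (3 mol%), (S)-1-(1-hydroxy-4-methylpentan-2-yl)-3-mesityl-4,5-dihydroimidazolium hexafluorophosphate (4 mol%), 2 (slow addition), Et2O, −30 °C; then DMPU, 3, −30 °C → rt
Reagents that add atoms: none
Why: Copper-catalysed asymmetric conjugate addition of a Grignard reagent to an α-methyl cyclic enone sets C10 under control of the chiral carbene ligand, and C-alkylation of the regiodefined magnesium enolate anti to the new vinyl group then sets quaternary C5 with its methyl cis to the vinyl group.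

Step 2
Reactants: 5
Product: 6 (6S,7S)-7-ethenyl-6-methyl-6-(2-methylidenebutyl)-1,4-dioxaspiro[4.5]decane
Conditions: (TMSOCH2)2, TMSOTf (5 mol%), CH2Cl2, −20 → 0 °C; pyridine quench
Reagents that add atoms: 1,2-bis(trimethylsilyloxy)ethane, C[Si](C)(C)OCCO[Si](C)(C)C
Why: Noyori ketalisation by silyl transfer masks the only carbonyl group (C4) under aprotic conditions that should not migrate the 1,1-disubstituted double bond.

Step 3
Reactants: 6
Product: 8 2-[(6S,7S)-6-methyl-6-(2-methylidenebutyl)-1,4-dioxaspiro[4.5]decan-7-yl]ethan-1-ol, via alkyl catecholboronate 7 (not isolated)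
Conditions: catecholborane, RhCl(PPh3)3 (2 mol%), THF, rt; then NaOH (3 M aq), H2O2 (30%), 0 °C → rt
Reagents that add atoms: hydrogen peroxide, OO
Why: Rhodium-catalysed hydroboration–oxidation should react at the monosubstituted vinyl group in preference to the 1,1-disubstituted alkene and place the oxygen on the terminal carbon (C11).

Step 4
Reactants: 8
Product: 9 2-[(6S,7S)-6-methyl-6-(2-methylidenebutyl)-1,4-dioxaspiro[4.5]decan-7-yl]acetaldehyde
Conditions: Dess–Martin periodinane, pyridine, CH2Cl2, 0 °C → rt
Reagents that add atoms: none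
Why: Dess–Martin oxidation of a primary alcohol to the aldehyde under buffered conditions that the dioxolane and the alkene tolerate.

Step 5
Reactants: 10 methyl 4-hydroxy-3-iodobenzoate
Product: 11 methyl 4-(benzyloxy)-3-iodobenzoate
Conditions: BnBr, K2CO3, DMF, rt
Reagents that add atoms: benzyl bromide, BrCc1ccccc1
Why: Williamson etherification gives a benzyl ether that withstands the organometallic, enolate and radical steps and is removed by hydrogenolysis before the exocyclic alkene exists.

Step 6
Reactants: 11 methyl 4-(benzyloxy)-3-iodobenzoate; 9 aldehyde from step 4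
Product: 13 methyl 4-(benzyloxy)-3-{1-hydroxy-2-[(6S,7S)-6-methyl-6-(2-methylidenebutyl)-1,4-dioxaspiro[4.5]decan-7-yl]ethyl}benzoate, via aryl Grignard reagent 12 (not isolated)
Conditions: 11, i-PrMgCl·LiCl, THF, −40 °C; then 9, −40 → −10 °C; aq NH4Cl
Reagents that add atoms: none
Why: Iodine–magnesium exchange at low temperature spares the methyl ester and the aryl Grignard reagent adds to the aldehyde (1,2-addition), forming the C11–aryl bond; the carbinol centre is left uncontrolled because it is oxidised next.

Step 7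
Reactants: 13
Product: 14 methyl 4-(benzyloxy)-3-{[(6S,7S)-6-methyl-6-(2-methylidenebutyl)-1,4-dioxaspiro[4.5]decan-7-yl]acetyl}benzoate
Conditions: Dess–Martin periodinane, pyridine, CH2Cl2, rt
Reagents that add atoms: none
Why: Dess–Martin oxidation of the secondary benzylic alcohol gives the C11 aryl ketone.

Step 8
Reactants: 14
Product: 16 methyl 4-(benzyloxy)-3-{2-[(6S,7S)-6-methyl-6-(2-methylidenebutyl)-1,4-dioxaspiro[4.5]decan-7-yl]propanoyl}benzoate, via lithium enolate 15 (not isolated)
Conditions: LiN(SiMe3)2, THF, −78 °C; then MeI, −78 → 0 °C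
Reagents that add atoms: iodomethane, CI
Why: Enolate alkylation at the only acidic position (C9, α to the aryl ketone) installs the C9 methyl group, as an epimer mixture that the key step erases.

Step 9
Reactants: 16
Product: 18 methyl 4-(benzyloxy)-3-{2-[(6S,7S)-6-methyl-6-(2-oxobutyl)-1,4-dioxaspiro[4.5]decan-7-yl]propanoyl}benzoate, via secondary ozonide 17 (not isolated)
Conditions: O3, CH2Cl2, −78 °C (stopped at first blue colour); then PPh3, −78 °C → rt
Reagents that add atoms: ozone, [O-][O+]=O
Why: Ozonolysis with reductive work-up cleaves the only remaining alkene to the C7 ethyl ketone, which is unveiled only now that C4 is masked and C9 is methylated.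

Step 10
Reactants: 18
Product: 20 methyl 4-(benzyloxy)-3-[(5S,8R,9S,10R)-4,4-ethylenedioxy-5,8,9-trimethyl-7-oxodecalin-9-carbonyl]benzoate, via dilithium bis-enolate 19 (not isolated)
Conditions: 18 added to LiN(i-Pr)2 (2.5 equiv), THF (0.02 M), −78 → −40 °C; then Fe(acac)3 (2.4 equiv), THF, −78 °C → rt
Reagents that add atoms: none
Why: Double deprotonation gives the bis-enolate (C8 kinetically, since the C6 methylene is neopentylic, and C9 as the only α-site of the aryl ketone); one-electron oxidation by trivalent iron turns the electron-richer ethyl-ketone enolate into an α-keto radical that adds to C9 of the aryl enolate, and a second oxidation of the resulting ketyl gives the 1,4-diketone. The closest known reaction type is the intramolecular oxidative heterocoupling of two lithium enolates with Fe(acac)3 or a copper carboxylate, which is known to form fully substituted carbons. Ring B closes in a 6-exo-trig mode (the C9=C11 enolate bond stays outside the new ring) through a chair-like transition state held by the trans-diequatorial C6 and C9 arms of ring A. C9 is controlled by that chair: the bulky aryl-enolate unit takes the equatorial site to avoid a 1,3-diaxial clash with the axial C5 methyl, so the C9 methyl ends axial and syn to it, and the C9 configuration of 18 does not matter because enolisation erases it. C8 should place its methyl equatorially in the same chair and stays correctable by enolisation through C7. The step needs C8–C9 coupling in preference to intermolecular dimerisation and to coupling at C6, which high dilution, the six- versus four-membered ring size and the absence of other enolisable sites (C4 as dioxolane, ester without α-hydrogen) should secure.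

Step 11
Reactants: 20
Product: 21 methyl 4-(benzyloxy)-3-{[(5S,8R,9S,10S)-4,4-ethylenedioxy-7-hydroxy-5,8,9-trimethyldecalin-9-yl]hydroxymethyl}benzoate
Conditions: NaOMe (0.2 equiv), MeOH–THF, rt; then NaBH4, 0 → 40 °C
Reagents that add atoms: none
Why: Catalytic methoxide first equilibrates C8 through the C7 enolate to the equatorial methyl epimer, then borohydride reduction turns both ketones into secondary alcohols whose configurations are irrelevant.

Step 12
Reactants: 21
Product: 23 methyl 4-(benzyloxy)-3-{[(5S,8R,9S,10S)-4,4-ethylenedioxy-5,8,9-trimethyl-7-(methylsulfanylcarbothioyloxy)decalin-9-yl](methylsulfanylcarbothioyloxy)methyl}benzoate, via disodium bis-xanthate 22 (not isolated)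
Conditions: NaH, imidazole (cat.), CS2, THF, 0 °C → rt; then MeI
Reagents that add atoms: carbon disulfide, S=C=S; iodomethane, CI
Why: Xanthate formation (alkoxide addition to CS2, then S-methylation) activates both hydroxyl groups for radical deoxygenation.

Step 13
Reactants: 23
Product: 24 methyl 4-(benzyloxy)-3-{[(5S,8S,9R,10S)-4,4-ethylenedioxy-5,8,9-trimethyldecalin-9-yl]methyl}benzoate
Conditions: Bu3SnH, AIBN (cat.), toluene, 90 °C
Reagents that add atoms: none
Why: Double Barton–McCombie deoxygenation removes the C7 and C11 oxygens through a secondary and a benzylic radical, which avoids the skeletal shifts that a C11 cation next to quaternary C9 would invite.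

Step 14
Reactants: 24
Product: 26 methyl 4-hydroxy-3-{[(5S,8S,9R,10S)-5,8,9-trimethyl-4-oxodecalin-9-yl]methyl}benzoate, via phenol ketal 25 (not isolated)
Conditions: H2 (1 atm), Pd/C (10%), EtOAc–MeOH, rt; filtration; then HCl (2 M aq), THF, rt
Reagents that add atoms: water, O
Why: Hydrogenolysis of the benzyl ether while no alkene is present, followed by acid hydrolysis of the dioxolane, frees the phenol and the C4 ketone.

Step 15
Reactants: 26
Product: 27 dictyoceratin C
Conditions: Ph3PCH3Br, KOt-Bu (excess), toluene, 90 °C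
Reagents that add atoms: methyltriphenylphosphonium bromide, C[P+](c1ccccc1)(c1ccccc1)c1ccccc1.[Br-]
Why: Wittig methylenation of the hindered C4 ketone with excess ylide, in which the phenoxide formed in the flask deactivates the para ester toward the ylide.

Compound list
1 | 2-methylcyclohex-2-en-1-one | CC1=CCCCC1=O | starting material
2 | ethenylmagnesium bromide | C=C[Mg]Br | starting material
3 | 2-(bromomethyl)but-1-ene | C=C(CC)CBr | starting material
4 | bromomagnesium (3S)-3-ethenyl-2-methylcyclohex-1-en-1-olate | CC1=C(O[Mg]Br)CCC[C@H]1C=C | intermediate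
5 | (2S,3S)-3-ethenyl-2-methyl-2-(2-methylidenebutyl)cyclohexan-1-one | CCC(=C)C[C@@]1(C)[C@H](C=C)CCCC1=O | intermediate
6 | (6S,7S)-7-ethenyl-6-methyl-6-(2-methylidenebutyl)-1,4-dioxaspiro[4.5]decane | CCC(=C)C[C@@]1(C)[C@H](C=C)CCCC12OCCO2 | intermediate
7 | 2-{2-[(6S,7R)-6-methyl-6-(2-methylidenebutyl)-1,4-dioxaspiro[4.5]decan-7-yl]ethyl}-1,3,2-benzodioxaborole | CCC(=C)C[C@@]1(C)[C@H](CCB2Oc3ccccc3O2)CCCC12OCCO2 | intermediate
8 | 2-[(6S,7S)-6-methyl-6-(2-methylidenebutyl)-1,4-dioxaspiro[4.5]decan-7-yl]ethan-1-ol | CCC(=C)C[C@@]1(C)[C@H](CCO)CCCC12OCCO2 | intermediate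
9 | 2-[(6S,7S)-6-methyl-6-(2-methylidenebutyl)-1,4-dioxaspiro[4.5]decan-7-yl]acetaldehyde | CCC(=C)C[C@@]1(C)[C@H](CC=O)CCCC12OCCO2 | intermediate
10 | methyl 4-hydroxy-3-iodobenzoate | COC(=O)c1ccc(O)c(I)c1 | starting material
11 | methyl 4-(benzyloxy)-3-iodobenzoate | COC(=O)c1ccc(OCc2ccccc2)c(I)c1 | intermediate
12 | [2-(benzyloxy)-5-(methoxycarbonyl)phenyl]magnesium chloride (LiCl complex) | COC(=O)c1ccc(OCc2ccccc2)c([Mg]Cl)c1 | intermediate
13 | methyl 4-(benzyloxy)-3-{1-hydroxy-2-[(6S,7S)-6-methyl-6-(2-methylidenebutyl)-1,4-dioxaspiro[4.5]decan-7-yl]ethyl}benzoate, both C11 epimers | CCC(=C)C[C@@]1(C)[C@H](CC(O)c2cc(C(=O)OC)ccc2OCc2ccccc2)CCCC12OCCO2 | intermediate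
14 | methyl 4-(benzyloxy)-3-{[(6S,7S)-6-methyl-6-(2-methylidenebutyl)-1,4-dioxaspiro[4.5]decan-7-yl]acetyl}benzoate | CCC(=C)C[C@@]1(C)[C@H](CC(=O)c2cc(C(=O)OC)ccc2OCc2ccccc2)CCCC12OCCO2 | intermediate
15 | lithium enolate of 14 (C9=C11) | CCC(=C)C[C@@]1(C)[C@H](C=C(O[Li])c2cc(C(=O)OC)ccc2OCc2ccccc2)CCCC12OCCO2 | intermediate
16 | methyl 4-(benzyloxy)-3-{2-[(6S,7S)-6-methyl-6-(2-methylidenebutyl)-1,4-dioxaspiro[4.5]decan-7-yl]propanoyl}benzoate, both C9 epimers | CCC(=C)C[C@@]1(C)[C@H](C(C)C(=O)c2cc(C(=O)OC)ccc2OCc2ccccc2)CCCC12OCCO2 | intermediate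
17 | secondary ozonide (3-ethyl-1,2,4-trioxolan-3-yl)methyl derivative of 16 | CCC1(OCOO1)C[C@@]2(C)[C@H](C(C)C(=O)c3cc(C(=O)OC)ccc3OCc3ccccc3)CCCC24OCCO4 | intermediate
18 | methyl 4-(benzyloxy)-3-{2-[(6S,7S)-6-methyl-6-(2-oxobutyl)-1,4-dioxaspiro[4.5]decan-7-yl]propanoyl}benzoate, both C9 epimers (precursor of the key step) | CCC(=O)C[C@@]1(C)[C@H](C(C)C(=O)c2cc(C(=O)OC)ccc2OCc2ccccc2)CCCC12OCCO2 | intermediate
19 | dilithium bis-enolate of 18 (C7=C8 and C9=C11) | CC=C(O[Li])C[C@@]1(C)[C@H](C(C)=C(O[Li])c2cc(C(=O)OC)ccc2OCc2ccccc2)CCCC12OCCO2 | intermediate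
20 | methyl 4-(benzyloxy)-3-[(5S,8R,9S,10R)-4,4-ethylenedioxy-5,8,9-trimethyl-7-oxodecalin-9-carbonyl]benzoate; trans-decalin, 9α-aroyl (product of the key step) | O1CCOC12CCC[C@H]3[C@](C)(C(=O)c4cc(C(=O)OC)ccc4OCc4ccccc4)[C@@H](C)C(=O)C[C@]23C | intermediate
21 | methyl 4-(benzyloxy)-3-{[(5S,8R,9S,10S)-4,4-ethylenedioxy-7-hydroxy-5,8,9-trimethyldecalin-9-yl]hydroxymethyl}benzoate, epimers at C7 and C11 | O1CCOC12CCC[C@H]3[C@](C)(C(O)c4cc(C(=O)OC)ccc4OCc4ccccc4)[C@@H](C)C(O)C[C@]23C | intermediate
22 | disodium 7,11-bis(dithiocarbonate) of 21 | [Na+].[Na+].O1CCOC12CCC[C@H]3[C@](C)(C(OC(=S)[S-])c4cc(C(=O)OC)ccc4OCc4ccccc4)[C@@H](C)C(OC(=S)[S-])C[C@]23C | intermediate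
23 | 7,11-bis(S-methyl dithiocarbonate) of 21 | O1CCOC12CCC[C@H]3[C@](C)(C(OC(=S)SC)c4cc(C(=O)OC)ccc4OCc4ccccc4)[C@@H](C)C(OC(=S)SC)C[C@]23C | intermediate
24 | methyl 4-(benzyloxy)-3-{[(5S,8S,9R,10S)-4,4-ethylenedioxy-5,8,9-trimethyldecalin-9-yl]methyl}benzoate | O1CCOC12CCC[C@H]3[C@](C)(Cc4cc(C(=O)OC)ccc4OCc4ccccc4)[C@@H](C)CC[C@]23C | intermediate
25 | methyl 3-{[(5S,8S,9R,10S)-4,4-ethylenedioxy-5,8,9-trimethyldecalin-9-yl]methyl}-4-hydroxybenzoate | O1CCOC12CCC[C@H]3[C@](C)(Cc4cc(C(=O)OC)ccc4O)[C@@H](C)CC[C@]23C | intermediate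
26 | methyl 4-hydroxy-3-{[(5S,8S,9R,10S)-5,8,9-trimethyl-4-oxodecalin-9-yl]methyl}benzoate | O=C1CCC[C@H]2[C@](C)(Cc3cc(C(=O)OC)ccc3O)[C@@H](C)CC[C@]12C | intermediate
27 | dictyoceratin C, methyl 4-hydroxy-3-{[(5S,8S,9R,10S)-5,8,9-trimethyl-4-methylidenedecalin-9-yl]methyl}benzoate | C=C1CCC[C@H]2[C@](C)(Cc3cc(C(=O)OC)ccc3O)[C@@H](C)CC[C@]12C | target

Total step count: 15
Longest linear sequence: 14 steps (steps 1–4 and 6–15, from 1 to 27); step 5 is a one-step side branch.

Steps most likely to fail

Step 10 (key step). The second deprotonation at the hindered C9–H may stay incomplete. Bond formation between a secondary and a fully substituted enolate carbon may also be outrun by return to 18 or by intermolecular coupling. Attack on the other face of the C9 enolate would give a C9 epimer that cannot be corrected. Fallback: setting out from 18, the two enol oxygens are first joined through silicon; LiN(i-Pr)2 and then i-Pr2SiCl2 at high dilution should give the cyclic diisopropylsilylene bis-enol ether F1. Oxidation of F1 with (NH4)2Ce(NO3)6 and NaHCO3 in MeCN at −10 °C is a known silicon-tethered oxidative coupling of enol silanes; it runs through an enol-ether radical cation held next to its partner by the tether, not through a dianion, and after loss of the silicon bridge it comes back to the route at 20.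

Step 1. Enantiofacial discrimination may be poor with an sp2 Grignard reagent, and C-alkylation of the magnesium enolate may be slow. Fallback: setting out from 1, 2 and 3, the same conjugate addition–alkylation is run under achiral copper catalysis (CuBr·SMe2) to give the racemic trans ketone F2. Ketalisation with (2R,3R)-butane-2,3-diol (TsOH, benzene, reflux) gives the diastereomeric ketals F3 and F4, which are separated by chromatography. Hydrolysis of F3 (aq HCl, THF) comes back to the route at 5, so the stereocontrol is changed from catalyst control to a resolution through diastereomers.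

Step 12. Thiocarbonylation of the neopentylic, aryl-flanked C11 alkoxide may be incomplete because its addition to CS2 is reversible, and O-methylation by MeI may then compete. Fallback: setting out from 21, only the less hindered C7 hydroxyl is activated with PhOC(S)Cl, pyridine and DMAP to give the C7 phenyl thionocarbonate F5. Bu3SnH and AIBN then give the C7-deoxygenated benzylic alcohol F6. Hydrogenation of F6 over Pd/C in AcOH with a trace of HClO4 cleaves the benzyl ether to the ortho-hydroxybenzylic alcohol F7, which loses water to the ortho-quinone methide F8; this is reduced in the same flask to 25, and the aqueous acid gives 26, where the route is rejoined. The C11 oxygen is thus removed by an ionic, hydrogenolytic path instead of a radical one.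

Further compounds
F1 | step 10 | cyclic diisopropylsilylene bis-enol ether of 18 (silicon bridging the C7 and C11 enol oxygens) | CC=C1C[C@@]2(C)[C@H](C(C)=C(O[Si](C(C)C)(C(C)C)O1)c1cc(C(=O)OC)ccc1OCc1ccccc1)CCCC23OCCO3
F2 | step 1 | racemic trans-3-ethenyl-2-methyl-2-(2-methylidenebutyl)cyclohexan-1-one (5 with its enantiomer; one enantiomer drawn) | CCC(=C)C[C@@]1(C)[C@H](C=C)CCCC1=O
F3 | step 1 | (2R,3R,6S,7S)-7-ethenyl-2,3,6-trimethyl-6-(2-methylidenebutyl)-1,4-dioxaspiro[4.5]decane | CCC(=C)C[C@@]1(C)[C@H](C=C)CCCC12O[C@H](C)[C@@H](C)O2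
F4 | step 1 | (2R,3R,6R,7R)-7-ethenyl-2,3,6-trimethyl-6-(2-methylidenebutyl)-1,4-dioxaspiro[4.5]decane | CCC(=C)C[C@]1(C)[C@@H](C=C)CCCC12O[C@H](C)[C@@H](C)O2
F5 | step 12 | C7 O-phenyl thionocarbonate of 21 (C11 hydroxyl free) | O1CCOC12CCC[C@H]3[C@](C)(C(O)c4cc(C(=O)OC)ccc4OCc4ccccc4)[C@@H](C)C(OC(=S)Oc4ccccc4)C[C@]23C
F6 | step 12 | methyl 4-(benzyloxy)-3-{[4,4-ethylenedioxy-5,8,9-trimethyldecalin-9-yl]hydroxymethyl}benzoate (C7 deoxygenated) | O1CCOC12CCC[C@H]3[C@](C)(C(O)c4cc(C(=O)OC)ccc4OCc4ccccc4)[C@@H](C)CC[C@]23C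
F7 | step 12 | methyl 3-{[4,4-ethylenedioxy-5,8,9-trimethyldecalin-9-yl]hydroxymethyl}-4-hydroxybenzoate | O1CCOC12CCC[C@H]3[C@](C)(C(O)c4cc(C(=O)OC)ccc4O)[C@@H](C)CC[C@]23C
F8 | step 12 | ortho-quinone methide from F7 (C11=C1′, C6′=O) | O1CCOC12CCC[C@H]3[C@](C)(C=C4C=C(C(=O)OC)C=CC4=O)[C@@H](C)CC[C@]23C
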